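**Plan**

1. Numbering: C1 bears ring C (the pendant guaiacyl ring), C2 the CH2OH group, C3 the CHO group, and C4 is the vinylic CH of ring B; ring A is the fused benzene ring (OH on C7, OMe on C8).
2. Enabling feature: C3 and its formyl carbon are an acetaldehyde unit lying between C2, which can be the β-carbon of a nitroalkene (its nitro carbon becoming the CH2OH carbon), and C4, the formyl carbon of a ring A benzaldehyde; the C4=C3–CHO enal of ring B is therefore an aldol condensation product.
3. Cuts, in retrosynthetic order: C2–C3 and C3=C4 (one step), C2–CH2N (Henry reaction), C1–C8a (aryllithium plus nitrostyrene); every carbon then comes from two vanillin units, two nitromethane units and acetaldehyde.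
4. Forward: rings A and C are joined at C1, the chain is grown to a 3,3-diaryl-1-nitropropene, ring B (the only ring formed) is closed by Michael addition/aldol condensation, and the nitromethyl group is then turned into CH2OH before the phenols are freed.
5. Stereochemistry: C2 is set by the (S)-diarylprolinol silyl ether catalyst in the Michael addition and C1 by dynamic kinetic resolution of the base-labile racemic centre in the same step (1,2-trans by acyclic 1,2-induction); C1 is not touched afterwards, and C2 is epimerizable only in aldehyde 18, where the 1,2-trans isomer is expected to be the more stable one.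

Key step: step 6

Assumption: the (S)-configured catalyst is taken to attack the nitroalkene of 11 with the facial sense established for β-aryl nitroalkenes, which corresponds to 3S in adduct 13 and 2R in 15.

**Route**

Step 1
Reactants: 1 vanillin
Product: 2 3-methoxy-4-(triisopropylsilyloxy)benzaldehyde
Conditions: TIPSCl, imidazole, DMF, rt
Reagents that add atoms: triisopropylsilyl chloride, CC(C)[Si](Cl)(C(C)C)C(C)C
Why: Imidazole-mediated O-silylation of the phenol; the triisopropylsilyl ether is chosen because it does not direct lithiation and should survive n-BuLi, alkoxide bases and dilute acid in the later steps.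

Step 2
Reactants: 2 3-methoxy-4-(triisopropylsilyloxy)benzaldehyde
Product: 3 4-(dimethoxymethyl)-2-methoxy-1-(triisopropylsilyloxy)benzene
Conditions: HC(OMe)3, MeOH, TsOH·H2O (cat.), rt
Reagents that add atoms: trimethyl orthoformate, COC(OC)OC; methanol, CO
Why: Acid-catalysed acetalization with the orthoformate as water scavenger; the dimethyl acetal masks the formyl group and will direct lithiation to the ring position between itself and the methoxy group.

Step 3
Reactants: 2 3-methoxy-4-(triisopropylsilyloxy)benzaldehyde; 4 nitromethane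
Product: 5 (E)-2-methoxy-4-(2-nitroethenyl)-1-(triisopropylsilyloxy)benzene
Conditions: CH3NO2, NH4OAc, AcOH, 90 °C
Reagents that add atoms: none
Why: Henry condensation of an aromatic aldehyde under ammonium acetate catalysis, which dehydrates in the same pot to the thermodynamically favoured (E)-nitrostyrene.

Step 4
Reactants: 3 4-(dimethoxymethyl)-2-methoxy-1-(triisopropylsilyloxy)benzene; 5 (E)-2-methoxy-4-(2-nitroethenyl)-1-(triisopropylsilyloxy)benzene
Product: 8 rac-2-[6-(dimethoxymethyl)-2-methoxy-3-(triisopropylsilyloxy)phenyl]-2-[3-methoxy-4-(triisopropylsilyloxy)phenyl]acetaldehyde, via aryllithium 6 (not isolated), via lithium nitronate 7 (not isolated)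
Conditions: n-BuLi, THF, 0 °C; 5, −78 °C; then KMnO4, MgSO4, H2O, 0 °C
Reagents that add atoms: potassium permanganate, [K+].[O-][Mn](=O)(=O)=O
Why: Directed ortho-metalation between the acetal and methoxy groups (the bulky silyloxy group does not compete), conjugate addition of the aryllithium to the nitrostyrene and permanganate oxidation of the resulting nitronate in the Nef sense, which is much faster than attack on the arenes, should give the aldehyde with C1 formed as a racemate, as wanted for the later resolution.

Step 5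
Reactants: 8 rac-2,2-diarylacetaldehyde; 4 nitromethane
Product: 11 rac-(E)-3-[6-(dimethoxymethyl)-2-methoxy-3-(triisopropylsilyloxy)phenyl]-3-[3-methoxy-4-(triisopropylsilyloxy)phenyl]-1-nitroprop-1-ene, via nitro alcohol 9 (not isolated), via mesylate 10 (not isolated)
Conditions: CH3NO2, 1,1,3,3-tetramethylguanidine (10 mol %), THF, 0 °C; then MsCl, i-Pr2NEt, −30 → 0 °C
Reagents that add atoms: none
Why: Base-catalysed Henry addition followed by mesylation and E1cB elimination should give the (E)-nitroalkene; the carbinol centre of 9 is lost, C1 stays racemic, and the hindered amine at low temperature limits migration of the double bond toward C1.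

Step 6
Reactants: 11 rac-(E)-3,3-diaryl-1-nitroprop-1-ene (ring A aldehyde masked as dimethyl acetal); 12 acetaldehyde
Product: 15 (1S,2R)-8-methoxy-1-[3-methoxy-4-(triisopropylsilyloxy)phenyl]-2-(nitromethyl)-7-(triisopropylsilyloxy)-1,2-dihydronaphthalene-3-carbaldehyde, via Michael adduct 13 (not isolated), via nitro dialdehyde 14 (not isolated)
Conditions: (S)-α,α-diphenylprolinol trimethylsilyl ether (20 mol %), CH3CHO (slow addition), 1,4-dioxane, rt; then AcOH, H2O, 40 °C
Reagents that add atoms: none
Why: Proposed new method: the (S)-catalyst turns acetaldehyde into its enamine, which adds to C2 of the nitroalkene (C2–C3) to give nitro aldehyde 13; aqueous acetic acid then frees the ring A aldehyde, and the enamine of 14 attacks that formyl carbon (C4) and loses water to the conjugated enal (C3=C4). The closest known chemistry is the diarylprolinol silyl ether-catalysed Michael addition of acetaldehyde to nitroalkenes and amine-catalysed Michael/aldol condensation sequences that close cyclohexene carbaldehydes, whereas dynamic kinetic resolution of a γ-stereogenic nitroalkene within such a sequence has not been shown. Ring B closes by a 6-(enolexo)-exo-trig aldol addition followed by E1cB loss of water. C2 is controlled by the catalyst, whose diphenyl(trimethylsilyloxy)methyl group shields one face of the anti enamine so that the acyclic synclinal transition state reaches the same face of C2 as with β-nitrostyrene; C1 is controlled by dynamic kinetic resolution, because the free amine exchanges the doubly benzylic γ-hydrogen of 11 through the dienyl nitronate and only (S)-11 offers that face anti to the bulky 2,6-disubstituted ring A aryl with the C1 hydrogen next to the incoming enamine, which leads to the 1,2-trans series. The step needs conjugate addition to be slower than C1 epimerization and the nitronate not to be trapped: slow addition of acetaldehyde serves the first, and the acetal mask on ring A the second, since a free ortho-formyl group would capture the dienyl nitronate in an intramolecular Henry reaction and aromatize to a nitronaphthalene. The β,γ-unsaturated nitro isomer of 11 is not a dead end, because it returns to 11 through the same nitronate.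

Step 7
Reactants: 15 (1S,2R)-2-(nitromethyl)-1,2-dihydronaphthalene-3-carbaldehyde
Product: 16 2-[(1S,2R)-8-methoxy-1-[3-methoxy-4-(triisopropylsilyloxy)phenyl]-2-(nitromethyl)-7-(triisopropylsilyloxy)-1,2-dihydronaphthalen-3-yl]-1,3-dioxolane
Conditions: TMSOCH2CH2OTMS, TMSOTf (cat.), CH2Cl2, −78 → −20 °C
Reagents that add atoms: 1,2-bis(trimethylsilyloxy)ethane, C[Si](C)(C)OCCO[Si](C)(C)C
Why: TMSOTf-catalysed silyl-transfer acetalization should protect the enal at low temperature without moving the double bond, so that the C3 formyl group survives the oxidative Nef step and the hydride reduction.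

Step 8
Reactants: 16 nitromethyl dioxolane
Product: 18 (1S,2R)-3-(1,3-dioxolan-2-yl)-8-methoxy-1-[3-methoxy-4-(triisopropylsilyloxy)phenyl]-7-(triisopropylsilyloxy)-1,2-dihydronaphthalene-2-carbaldehyde, via potassium nitronate 17 (not isolated)
Conditions: t-BuOK, THF, 0 °C; then KMnO4, MgSO4, H2O, 0 °C
Reagents that add atoms: potassium permanganate, [K+].[O-][Mn](=O)(=O)=O
Why: Nef reaction in its permanganate form: the nitronate should be oxidized to the aldehyde within minutes at 0 °C, faster than the trisubstituted styrene double bond, while the basic medium leaves the acetal and the silyl ethers intact and C2 is not deprotonated in the nitronate.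

Step 9
Reactants: 18 C2 aldehyde (used crude)
Product: 19 [(1S,2R)-3-(1,3-dioxolan-2-yl)-8-methoxy-1-[3-methoxy-4-(triisopropylsilyloxy)phenyl]-7-(triisopropylsilyloxy)-1,2-dihydronaphthalen-2-yl]methanol
Conditions: NaBH4, MeOH, THF, 0 °C
Reagents that add atoms: none
Why: Hydride reduction of the only free aldehyde, carried out at once on the crude material to forestall epimerization at C2 or migration of the double bond.

Step 10
Reactants: 19 protected alcohol
Product: 21 vitedoin A, via bis-phenol acetal 20 (not isolated)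
Conditions: TBAF, AcOH, THF, 0 °C → rt; then 1 M HCl, rt
Reagents that add atoms: water, O
Why: Fluoride cleavage of both aryl silyl ethers followed by acid hydrolysis of the allylic dioxolane in the same flask should release the hydroxy enal, neither stereocentre being acidic under these conditions.

**Compound list**

1 | vanillin (4-hydroxy-3-methoxybenzaldehyde) | O=Cc1ccc(O)c(OC)c1 | starting material
2 | 3-methoxy-4-(triisopropylsilyloxy)benzaldehyde | O=Cc1ccc(O[Si](C(C)C)(C(C)C)C(C)C)c(OC)c1 | intermediate
3 | 4-(dimethoxymethyl)-2-methoxy-1-(triisopropylsilyloxy)benzene | COC(OC)c1ccc(O[Si](C(C)C)(C(C)C)C(C)C)c(OC)c1 | intermediate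
4 | nitromethane | C[N+](=O)[O-] | starting material
5 | (E)-2-methoxy-4-(2-nitroethenyl)-1-(triisopropylsilyloxy)benzene | COc1cc(/C=C/[N+](=O)[O-])ccc1O[Si](C(C)C)(C(C)C)C(C)C | intermediate
6 | [6-(dimethoxymethyl)-2-methoxy-3-(triisopropylsilyloxy)phenyl]lithium | [Li]c1c(C(OC)OC)ccc(O[Si](C(C)C)(C(C)C)C(C)C)c1OC | intermediate
7 | lithium nitronate of rac-2-[6-(dimethoxymethyl)-2-methoxy-3-(triisopropylsilyloxy)phenyl]-2-[3-methoxy-4-(triisopropylsilyloxy)phenyl]-1-nitroethane | [Li+].[O-][N+]([O-])=CC(c1ccc(O[Si](C(C)C)(C(C)C)C(C)C)c(OC)c1)c1c(C(OC)OC)ccc(O[Si](C(C)C)(C(C)C)C(C)C)c1OC | intermediate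
8 | rac-2-[6-(dimethoxymethyl)-2-methoxy-3-(triisopropylsilyloxy)phenyl]-2-[3-methoxy-4-(triisopropylsilyloxy)phenyl]acetaldehyde | O=CC(c1ccc(O[Si](C(C)C)(C(C)C)C(C)C)c(OC)c1)c1c(C(OC)OC)ccc(O[Si](C(C)C)(C(C)C)C(C)C)c1OC | intermediate
9 | 3-[6-(dimethoxymethyl)-2-methoxy-3-(triisopropylsilyloxy)phenyl]-3-[3-methoxy-4-(triisopropylsilyloxy)phenyl]-1-nitropropan-2-ol (mixture of diastereomers) | [O-][N+](=O)CC(O)C(c1ccc(O[Si](C(C)C)(C(C)C)C(C)C)c(OC)c1)c1c(C(OC)OC)ccc(O[Si](C(C)C)(C(C)C)C(C)C)c1OC | intermediate
10 | methanesulfonate of 9 | [O-][N+](=O)CC(OS(C)(=O)=O)C(c1ccc(O[Si](C(C)C)(C(C)C)C(C)C)c(OC)c1)c1c(C(OC)OC)ccc(O[Si](C(C)C)(C(C)C)C(C)C)c1OC | intermediate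
11 | rac-(E)-3-[6-(dimethoxymethyl)-2-methoxy-3-(triisopropylsilyloxy)phenyl]-3-[3-methoxy-4-(triisopropylsilyloxy)phenyl]-1-nitroprop-1-ene | [O-][N+](=O)/C=C/C(c1ccc(O[Si](C(C)C)(C(C)C)C(C)C)c(OC)c1)c1c(C(OC)OC)ccc(O[Si](C(C)C)(C(C)C)C(C)C)c1OC | intermediate
12 | acetaldehyde | CC=O | starting material
13 | (3S)-3-[(S)-[6-(dimethoxymethyl)-2-methoxy-3-(triisopropylsilyloxy)phenyl][3-methoxy-4-(triisopropylsilyloxy)phenyl]methyl]-4-nitrobutanal | COc1cc([C@H]([C@H](CC=O)C[N+](=O)[O-])c2c(C(OC)OC)ccc(O[Si](C(C)C)(C(C)C)C(C)C)c2OC)ccc1O[Si](C(C)C)(C(C)C)C(C)C | intermediate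
14 | (3S)-3-[(S)-[6-formyl-2-methoxy-3-(triisopropylsilyloxy)phenyl][3-methoxy-4-(triisopropylsilyloxy)phenyl]methyl]-4-nitrobutanal | COc1cc([C@H]([C@H](CC=O)C[N+](=O)[O-])c2c(C=O)ccc(O[Si](C(C)C)(C(C)C)C(C)C)c2OC)ccc1O[Si](C(C)C)(C(C)C)C(C)C | intermediate
15 | (1S,2R)-8-methoxy-1-[3-methoxy-4-(triisopropylsilyloxy)phenyl]-2-(nitromethyl)-7-(triisopropylsilyloxy)-1,2-dihydronaphthalene-3-carbaldehyde (1,2-trans) | COc1cc([C@H]2c3c(ccc(O[Si](C(C)C)(C(C)C)C(C)C)c3OC)C=C(C=O)[C@@H]2C[N+](=O)[O-])ccc1O[Si](C(C)C)(C(C)C)C(C)C | intermediate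
16 | 2-[(1S,2R)-8-methoxy-1-[3-methoxy-4-(triisopropylsilyloxy)phenyl]-2-(nitromethyl)-7-(triisopropylsilyloxy)-1,2-dihydronaphthalen-3-yl]-1,3-dioxolane | COc1cc([C@H]2c3c(ccc(O[Si](C(C)C)(C(C)C)C(C)C)c3OC)C=C(C4OCCO4)[C@@H]2C[N+](=O)[O-])ccc1O[Si](C(C)C)(C(C)C)C(C)C | intermediate
17 | potassium nitronate of 16 | [K+].COc1cc([C@H]2c3c(ccc(O[Si](C(C)C)(C(C)C)C(C)C)c3OC)C=C(C4OCCO4)[C@@H]2C=[N+]([O-])[O-])ccc1O[Si](C(C)C)(C(C)C)C(C)C | intermediate
18 | (1S,2R)-3-(1,3-dioxolan-2-yl)-8-methoxy-1-[3-methoxy-4-(triisopropylsilyloxy)phenyl]-7-(triisopropylsilyloxy)-1,2-dihydronaphthalene-2-carbaldehyde | COc1cc([C@H]2c3c(ccc(O[Si](C(C)C)(C(C)C)C(C)C)c3OC)C=C(C4OCCO4)[C@@H]2C=O)ccc1O[Si](C(C)C)(C(C)C)C(C)C | intermediate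
19 | [(1S,2R)-3-(1,3-dioxolan-2-yl)-8-methoxy-1-[3-methoxy-4-(triisopropylsilyloxy)phenyl]-7-(triisopropylsilyloxy)-1,2-dihydronaphthalen-2-yl]methanol | COc1cc([C@H]2c3c(ccc(O[Si](C(C)C)(C(C)C)C(C)C)c3OC)C=C(C4OCCO4)[C@@H]2CO)ccc1O[Si](C(C)C)(C(C)C)C(C)C | intermediate
20 | 4-[(1S,2R)-3-(1,3-dioxolan-2-yl)-7-hydroxy-2-(hydroxymethyl)-8-methoxy-1,2-dihydronaphthalen-1-yl]-2-methoxyphenol | COc1cc([C@H]2c3c(ccc(O)c3OC)C=C(C4OCCO4)[C@@H]2CO)ccc1O | intermediate
21 | vitedoin A, (1S,2R)-7-hydroxy-1-(4-hydroxy-3-methoxyphenyl)-2-(hydroxymethyl)-8-methoxy-1,2-dihydronaphthalene-3-carbaldehyde (1,2-trans) | COc1cc([C@H]2c3c(ccc(O)c3OC)C=C(C=O)[C@@H]2CO)ccc1O | target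

**Step count and risks**

Total: 10 steps. Longest linear sequence: 9 steps (steps 1, 2, 4, 5, 6, 7, 8, 9, 10; step 3 is a one-step branch from 2).

Step 6 (the only step with a new method). What may go wrong: the dynamic resolution stalls, either because C1 of 11 epimerizes too slowly relative to conjugate addition or because the two enantiomers are too weakly discriminated, so that cis and trans adducts form together and the enantiomeric purity of 15 erodes. The fallback uses known chemistry and sets out from 11. The Michael addition is run as an ordinary catalytic kinetic resolution: same catalyst, PhCO2H as acid buffer to suppress nitronate formation, 0 °C, stopped near half conversion. Adduct 13 is then isolated and separated from the unreacted (R)-enantiomer of 11 F1. F1 is racemized on its own with catalytic DBU in THF through the nitronate and fed back to the resolution. Isolated 13 is unmasked and cyclized in a separate operation (AcOH, H2O, pyrrolidine cat., 1,4-dioxane, 40 °C) through 14. The fallback returns to the route at 15.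

Step 5. What may go wrong: under the amine base the double bond migrates out of conjugation with the nitro group toward the diaryl carbon during mesylate elimination, and the nitro alcohol reverts by retro-Henry cleavage. The fallback sets out from 8 and avoids base at the nitroalkene stage. Wittig methylenation of 8 (Ph3PCH3Br, KHMDS, THF, −78 → 0 °C) gives 4-(dimethoxymethyl)-2-methoxy-3-[1-[3-methoxy-4-(triisopropylsilyloxy)phenyl]prop-2-enyl]-1-(triisopropylsilyloxy)benzene F2. Radical nitration–elimination of its terminal alkene (AgNO2, TEMPO, 4 Å MS, ClCH2CH2Cl, 70 °C) installs the (E)-nitroalkene. The fallback returns to the route at 11.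

Step 8. What may go wrong: permanganate attack on the electron-rich C3=C4 double bond competes with nitronate oxidation, or the α-branched aldehyde epimerizes at C2 and shifts its double bond before it is reduced. The fallback sets out from 16 and bypasses the aldehyde. NaNO2, AcOH, DMSO, 35 °C converts the primary nitro group directly, without strong base, into (1S,2R)-3-(1,3-dioxolan-2-yl)-8-methoxy-1-[3-methoxy-4-(triisopropylsilyloxy)phenyl]-7-(triisopropylsilyloxy)-1,2-dihydronaphthalene-2-carboxylic acid F3. Activation with i-BuOCOCl and N-methylmorpholine (THF, −15 °C) gives the isobutyl carbonic mixed anhydride F4, which is reduced in the same flask with NaBH4. The fallback returns to the route at 19.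

**Further compounds**

F1 | step 6 | (R)-(E)-3-[6-(dimethoxymethyl)-2-methoxy-3-(triisopropylsilyloxy)phenyl]-3-[3-methoxy-4-(triisopropylsilyloxy)phenyl]-1-nitroprop-1-ene | COc1cc([C@@H](/C=C/[N+](=O)[O-])c2c(C(OC)OC)ccc(O[Si](C(C)C)(C(C)C)C(C)C)c2OC)ccc1O[Si](C(C)C)(C(C)C)C(C)C
F2 | step 5 | rac-4-(dimethoxymethyl)-2-methoxy-3-[1-[3-methoxy-4-(triisopropylsilyloxy)phenyl]prop-2-enyl]-1-(triisopropylsilyloxy)benzene | C=CC(c1ccc(O[Si](C(C)C)(C(C)C)C(C)C)c(OC)c1)c1c(C(OC)OC)ccc(O[Si](C(C)C)(C(C)C)C(C)C)c1OC
F3 | step 8 | (1S,2R)-3-(1,3-dioxolan-2-yl)-8-methoxy-1-[3-methoxy-4-(triisopropylsilyloxy)phenyl]-7-(triisopropylsilyloxy)-1,2-dihydronaphthalene-2-carboxylic acid | COc1cc([C@H]2c3c(ccc(O[Si](C(C)C)(C(C)C)C(C)C)c3OC)C=C(C4OCCO4)[C@@H]2C(=O)O)ccc1O[Si](C(C)C)(C(C)C)C(C)C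
F4 | step 8 | isobutyl carbonic mixed anhydride of F3 | COc1cc([C@H]2c3c(ccc(O[Si](C(C)C)(C(C)C)C(C)C)c3OC)C=C(C4OCCO4)[C@@H]2C(=O)OC(=O)OCC(C)C)ccc1O[Si](C(C)C)(C(C)C)C(C)C
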